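**Retrosynthetic overview**

1. Target 29 ⇐ dialdehyde dimethyl ether 28 (chelation-assisted demethylation) ⇐ dibromide 26 (Br–Li exchange, DMF) ⇐ chroman 25; the C-9′ hydrogen and isobutyl group come from ketone 20 by organocerium addition and ionic hydrogenolysis.
2. Pyran ring (O–C-3′a) ⇐ hemiketal reduction of keto phenol 18; C-9′a quaternary centre ⇐ C-methylation of 1,3-diketone 16; C-9′–C-9′a bond ⇐ aldol of spiro ketone 11 with aldehyde 13, then oxidation.
3. Spiro ketone 11 ⇐ spiro-1,4-dione 8, by removing the carbonyl trans to the ring methyl (hydride, then Barton–McCombie).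
4. Dione 8 ⇐ geminal acylation of enone 5 with 6. The route rests on the spiro carbon (C-1 of the cyclohexene = C-3′ of the cyclopentane): its two cyclopentane neighbours, the O-bearing C-3′a and C-2′H2, are the two acyl carbons of a succinoyl unit placed on the carbonyl carbon of a 6-methyl-3-isopropylcyclohex-2-enone.
5. Enone 5 ⇐ (R)-carvone (hydrogenation, kinetic silyl enol ether, Saegusa–Ito). Ring order: cyclohexene (chiral pool) → cyclopentane (step 4) → arene attached (step 9) → pyran (steps 12–13).

Key step: step 4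

Remark: the enantiomeric purity of 5 equals the trans/cis purity of 2, so 2 is assumed to be freed from its cis epimer before step 2; primed locants refer to the cyclopenta[b]chromene half of the tetracycles (C-3′ spiro, C-3′a O–CH, C-9′ benzylic, C-9′a methyl-bearing carbon).

**Route**

Step 1
Reactants: 1 (R)-(−)-carvone
Product: 2 (2R,5R)-2-methyl-5-(propan-2-yl)cyclohexan-1-one (trans)
Conditions: H2 (1 atm), 10% Pd/C, EtOAc, rt; then NaOMe (cat.), MeOH, rt; chromatographic removal of the cis epimer
Reagents that add atoms: none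
Why: Catalytic hydrogenation saturates both C=C bonds without touching C-5, and base epimerisation α to the ketone should favour the diequatorial 2,5-trans isomer, so the methyl centre is set by relay from C-5 under equilibrium control.

Step 2
Reactants: 2 (2R,5R)-2-methyl-5-(propan-2-yl)cyclohexan-1-one
Product: 4 trimethyl{[(3S,6R)-6-methyl-3-(propan-2-yl)cyclohex-1-en-1-yl]oxy}silane, via lithium enolate 3 (not isolated)
Conditions: LDA (1.1 equiv), THF, −78 °C; TMSCl, −78 °C → rt
Reagents that add atoms: chlorotrimethylsilane C[Si](C)(C)Cl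
Why: Irreversible deprotonation with LDA at −78 °C removes the less hindered C-6 proton (kinetic enolate) and O-silylation fixes the Δ1(6) regiochemistry without epimerising the C-2 methyl centre.

Step 3
Reactants: 4 trimethyl{[(3S,6R)-6-methyl-3-(propan-2-yl)cyclohex-1-en-1-yl]oxy}silane
Product: 5 (6R)-6-methyl-3-(propan-2-yl)cyclohex-2-en-1-one
Conditions: Pd(OAc)2 (1.05 equiv), MeCN, rt
Reagents that add atoms: none
Why: Saegusa–Ito oxidation, in which palladium binds the enolate carbon on the face opposite the isopropyl group where the C-5 hydrogen is syn for β-hydride elimination, so the alkene enters on the isopropyl side, the C-5 centre is erased and the methyl centre survives the neutral conditions.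

Step 4
Reactants: 5 (6R)-6-methyl-3-(propan-2-yl)cyclohex-2-en-1-one; 6 1,2-bis(trimethylsilyloxy)cyclobutene
Product: 8 (10R)-10-methyl-7-(propan-2-yl)spiro[4.5]dec-6-ene-1,4-dione, via cyclobutanone aldol adduct 7 (not isolated)
Conditions: 6 (2.5 equiv), BF3·OEt2 (1.5 equiv), CH2Cl2, −78 °C; then TFA (excess), −78 → 0 °C
Reagents that add atoms: none
Why: BF3 activates the enone carbonyl and the bis-silyl enol ether 6 adds at C-1 (Mukaiyama aldol) to give the 2-silyloxycyclobutanone carbinol 7; acid then ionises the tertiary allylic carbinol and the ring acyl carbon migrates to the cationic carbon with loss of the silyl group (pinacol-type 4→5 ring expansion), so the former carbonyl carbon becomes the spiro carbon between two ketones. The closest known reaction is the one-pot geminal acylation of ketones and ketals with 6, which is known to be less dependable on conjugated enones. The cyclopentane-1,3-dione ring is closed by this 1,2-acyl shift onto the exocyclic cation, i.e. by enlargement of the cyclobutanone, and both C–C bonds to the spiro carbon are made in the one operation. No new stereocentre is created, because the spiro carbon carries two constitutionally identical acyl arms, and the methyl centre of 5 is only carried through as C-10 of 8. The step needs 1,2- rather than 1,4-addition, retention of the alkene position and no epimerisation of the α′-methyl centre: the β-isopropyl group would force conjugate attack to build a quaternary carbon and so disfavours it, the acyl shift can only deliver to the carbinol terminus of the allyl cation, and the low temperature protects the methyl centre, which is no longer α to a carbonyl once the aldol addition has occurred.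

Step 5
Reactants: 8 (10R)-10-methyl-7-(propan-2-yl)spiro[4.5]dec-6-ene-1,4-dione
Product: 9 (4S,5R,10R)-4-hydroxy-10-methyl-7-(propan-2-yl)spiro[4.5]dec-6-en-1-one
Conditions: NaBH4 (0.3 equiv), MeOH–CH2Cl2 (1:1), −78 °C
Reagents that add atoms: none
Why: Mono-reduction of a 2,2-disubstituted cyclopentane-1,3-dione, in which the carbonyl cis to the C-10 methyl is screened on one face by that methyl and would push its oxygen against it on reduction, so hydride should take the trans carbonyl (C-4) from the alkene side and thereby fix the spiro centre; the carbinol configuration is lost in step 7 and any C-1-reduced isomer can be separated and re-oxidised to 8.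

Step 6
Reactants: 9 (4S,5R,10R)-4-hydroxy-10-methyl-7-(propan-2-yl)spiro[4.5]dec-6-en-1-one
Product: 10 O-[(4S,5R,10R)-10-methyl-1-oxo-7-(propan-2-yl)spiro[4.5]dec-6-en-4-yl] O-phenyl carbonothioate
Conditions: PhOC(S)Cl, pyridine, DMAP (cat.), CH2Cl2, 0 °C → rt
Reagents that add atoms: O-phenyl chlorothionoformate S=C(Cl)Oc1ccccc1
Why: DMAP-catalysed acylation of the hindered secondary alcohol gives the thionocarbonate without forming the alkoxide that xanthate formation would need and that could open the β-hydroxy ketone by retro-aldol cleavage.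

Step 7
Reactants: 10 O-phenyl thionocarbonate of 9
Product: 11 (5R,10R)-10-methyl-7-(propan-2-yl)spiro[4.5]dec-6-en-1-one
Conditions: Bu3SnH (2 equiv), AIBN (cat.), toluene, 100 °C
Reagents that add atoms: none
Why: Barton–McCombie deoxygenation, in which the stannyl radical adds to C=S, the C–O bond fragments and the secondary radical takes hydrogen from the stannane; 3-exo closure onto the alkene or the ketone would build a bicyclo[2.1.0]pentane and should not compete, and the spiro centre is untouched.

Step 8
Reactants: 12 2-hydroxy-4,6-dimethoxybenzaldehyde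
Product: 13 2,4-dimethoxy-6-(methoxymethoxy)benzaldehyde
Conditions: MOMCl, i-Pr2NEt, CH2Cl2, 0 °C → reflux
Reagents that add atoms: chloromethyl methyl ether COCCl
Why: O-Alkylation of the chelated phenol masks the acidic OH for the enolate chemistry as an acetal that aqueous acid removes later.

Step 9
Reactants: 11 (5R,10R)-10-methyl-7-(propan-2-yl)spiro[4.5]dec-6-en-1-one; 13 2,4-dimethoxy-6-(methoxymethoxy)benzaldehyde
Product: 15 (5R,10R)-2-{[2,4-dimethoxy-6-(methoxymethoxy)phenyl](hydroxy)methyl}-10-methyl-7-(propan-2-yl)spiro[4.5]dec-6-en-1-one (diastereomer mixture), via lithium enolate 14 (not isolated)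
Conditions: LDA (1.1 equiv), THF, −78 °C; 13, −78 °C; AcOH quench at −78 °C
Reagents that add atoms: none
Why: Aldol addition, for which 11 has α-hydrogens only at C-2 (C-5 is quaternary) so that a single enolate adds to the non-enolisable aldehyde; the two new centres are left as a mixture because steps 10 and 11 erase them.

Step 10
Reactants: 15 aldol adduct
Product: 16 (5R,10R)-2-[2,4-dimethoxy-6-(methoxymethoxy)benzoyl]-10-methyl-7-(propan-2-yl)spiro[4.5]dec-6-en-1-one (keto/enol mixture)
Conditions: Dess–Martin periodinane (1.2 equiv), CH2Cl2, 0 °C → rt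
Reagents that add atoms: none
Why: Dess–Martin oxidation of the electron-rich benzylic β-hydroxy ketone gives the 1,3-diketone under near-neutral conditions that spare the MOM ether and the alkene.

Step 11
Reactants: 16 1,3-diketone
Product: 17 (2R,5R,10R)-2-[2,4-dimethoxy-6-(methoxymethoxy)benzoyl]-2,10-dimethyl-7-(propan-2-yl)spiro[4.5]dec-6-en-1-one
Conditions: MeI, K2CO3, acetone, rt
Reagents that add atoms: iodomethane CI
Why: C-Alkylation of the stabilised 1,3-diketone enolate, in which methyl iodide should approach C-2 from the cyclopentane face flanked by the flat =CH arm of the spiro carbon rather than the CHMe arm, whose methyl leans over the C-1 carbonyl, so that methyl and aroyl are placed as the target needs (substrate control).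

Step 12
Reactants: 17 methylated diketone
Product: 19 (1R,3′aS,6R,9′aS)-3′a-hydroxy-6′,8′-dimethoxy-6,9′a-dimethyl-3-(propan-2-yl)-1′,2′,3′a,9′a-tetrahydro-9′H-spiro[cyclohex-2-ene-1,3′-cyclopenta[b]chromen]-9′-one (cis-fused hemiketal), via keto phenol 18 (not isolated)
Conditions: 3 M aq. HCl, THF, 40 °C
Reagents that add atoms: none
Why: Acid hydrolysis of the MOM acetal frees the phenol, which adds to the cyclopentanone carbonyl (6-exo-trig) to give the cis-fused hemiketal in equilibrium with 18; acid is used in place of base so that retro-Claisen cleavage of the non-enolisable 1,3-diketone is avoided.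

Step 13
Reactants: 19 hemiketal
Product: 20 (1R,3′aS,6R,9′aR)-6′,8′-dimethoxy-6,9′a-dimethyl-3-(propan-2-yl)-1′,2′,3′a,9′a-tetrahydro-9′H-spiro[cyclohex-2-ene-1,3′-cyclopenta[b]chromen]-9′-one
Conditions: Et3SiH (5 equiv), BF3·OEt2 (3 equiv), CH2Cl2, −78 → −20 °C
Reagents that add atoms: none
Why: Lewis acid ionisation of the hemiketal to the cyclic oxocarbenium ion and hydride transfer from the silane (reductive deoxygenation of a lactol), in which hydride should enter C-3′a from the face of the 9′a-methyl and the alkene arm, anti to the C-9′a–C(=O) bond and the CHMe arm, giving the cis ring fusion while the low temperature spares the aryl ketone and the trisubstituted alkene.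

Step 14
Reactants: 20 chromanone; 21 1-bromo-2-methylpropane
Product: 24 (1R,3′aS,6R,9′R,9′aR)-6′,8′-dimethoxy-6,9′a-dimethyl-9′-(2-methylpropyl)-3-(propan-2-yl)-1′,2′,9′,9′a-tetrahydro-3′aH-spiro[cyclohex-2-ene-1,3′-cyclopenta[b]chromen]-9′-ol (expected epimer), via isobutylmagnesium bromide 22 (not isolated), via isobutylcerium dichloride 23 (not isolated)
Conditions: 21, Mg, THF, rt; anhydrous CeCl3, THF, −78 °C; 20, −78 → 0 °C; H2O
Reagents that add atoms: none
Why: Organocerium 1,2-addition, chosen because the ketone has no α-hydrogen and the cerium reagent suppresses the β-hydride reduction that an isobutyl Grignard reagent would give with this hindered, electron-rich aryl ketone; the carbinol configuration is irrelevant because step 15 ionises it.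

Step 15
Reactants: 24 tertiary benzylic alcohol
Product: 25 (1R,3′aR,6R,9′R,9′aS)-6′,8′-dimethoxy-6,9′a-dimethyl-9′-(2-methylpropyl)-3-(propan-2-yl)-1′,2′,9′,9′a-tetrahydro-3′aH-spiro[cyclohex-2-ene-1,3′-cyclopenta[b]chromene]
Conditions: Et3SiH (5 equiv), BF3·OEt2 (2 equiv), CH2Cl2, −78 → −40 °C
Reagents that add atoms: none
Why: SN1 ionisation to the 2,4,6-trioxygenated benzylic cation and hydride capture from the silane (ionic hydrogenolysis), in which the silane should approach the planar C-9′ from the convex face of the cis-fused pyran/cyclopentane unit (the face of 3′a-H and 9′a-CH3), leaving isobutyl on the cyclopentane side as in the target.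

Step 16
Reactants: 25 dimethoxy chroman
Product: 26 (1R,3′aR,6R,9′R,9′aS)-5′,7′-dibromo-6′,8′-dimethoxy-6,9′a-dimethyl-9′-(2-methylpropyl)-3-(propan-2-yl)-1′,2′,9′,9′a-tetrahydro-3′aH-spiro[cyclohex-2-ene-1,3′-cyclopenta[b]chromene]
Conditions: NBS (2.1 equiv), MeCN, 0 °C, dark
Reagents that add atoms: N-bromosuccinimide O=C1CCC(=O)N1Br
Why: Electrophilic aromatic bromination at the two remaining ring positions, each ortho/para to three oxygen donors, should be far faster than reaction at the isolated trisubstituted alkene under ionic conditions in the dark.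

Step 17
Reactants: 26 dibromide
Product: 28 (1R,3′aR,6R,9′R,9′aS)-6′,8′-dimethoxy-6,9′a-dimethyl-9′-(2-methylpropyl)-3-(propan-2-yl)-1′,2′,9′,9′a-tetrahydro-3′aH-spiro[cyclohex-2-ene-1,3′-cyclopenta[b]chromene]-5′,7′-dicarbaldehyde, via aryl dilithium 27 (not isolated)
Conditions: t-BuLi (4.4 equiv), THF, −78 °C; DMF (excess), −78 → 0 °C; H2O
Reagents that add atoms: N,N-dimethylformamide CN(C)C=O
Why: Double bromine–lithium exchange gives an aryl dilithium in which each C–Li bond is flanked by two alkoxy groups, and formylation with DMF followed by hydrolysis installs both aldehydes without any acid that could attack the alkene.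

Step 18
Reactants: 28 dialdehyde dimethyl ether
Product: 29 (1R,3′aR,6R,9′R,9′aS)-6′,8′-dihydroxy-6,9′a-dimethyl-9′-(2-methylpropyl)-3-(propan-2-yl)-1′,2′,9′,9′a-tetrahydro-3′aH-spiro[cyclohex-2-ene-1,3′-cyclopenta[b]chromene]-5′,7′-dicarbaldehyde (CNP0121396.1)
Conditions: BCl3 (excess), CH2Cl2, −78 → 0 °C; then H2O/NaHCO3
Reagents that add atoms: none
Why: Boron trichloride chelates each aldehyde carbonyl with its ortho methoxy group and chloride cleaves the O–CH3 bond (chelation-assisted demethylation), while the neopentyl-type secondary ring ether and the alkene should survive at low temperature.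

**Compound list**

1 | (R)-(−)-carvone | CC1=CC[C@H](CC1=O)C(C)=C | starting material
2 | (2R,5R)-2-methyl-5-(propan-2-yl)cyclohexan-1-one | C[C@@H]1CC[C@H](CC1=O)C(C)C | intermediate
3 | lithium (3S,6R)-6-methyl-3-(propan-2-yl)cyclohex-1-en-1-olate | [Li+].C[C@@H]1CC[C@H](C=C1[O-])C(C)C | intermediate (not isolated)
4 | trimethyl{[(3S,6R)-6-methyl-3-(propan-2-yl)cyclohex-1-en-1-yl]oxy}silane | C[C@@H]1CC[C@H](C=C1O[Si](C)(C)C)C(C)C | intermediate
5 | (6R)-6-methyl-3-(propan-2-yl)cyclohex-2-en-1-one | O=C1C=C(C(C)C)CC[C@H]1C | intermediate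
6 | 1,2-bis(trimethylsilyloxy)cyclobutene | C[Si](C)(C)OC1=C(O[Si](C)(C)C)CC1 | starting material
7 | 2-[(6R)-1-hydroxy-6-methyl-3-(propan-2-yl)cyclohex-2-en-1-yl]-2-(trimethylsilyloxy)cyclobutan-1-one (mixture at the two new centres) | C[C@@H]1CCC(C(C)C)=CC1(O)C2(O[Si](C)(C)C)CCC2=O | intermediate (not isolated)
8 | (10R)-10-methyl-7-(propan-2-yl)spiro[4.5]dec-6-ene-1,4-dione | O=C1CCC(=O)C12C=C(C(C)C)CC[C@H]2C | intermediate
9 | (4S,5R,10R)-4-hydroxy-10-methyl-7-(propan-2-yl)spiro[4.5]dec-6-en-1-one | O=C1CC[C@H](O)[C@@]12C=C(C(C)C)CC[C@H]2C | intermediate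
10 | O-[(4S,5R,10R)-10-methyl-1-oxo-7-(propan-2-yl)spiro[4.5]dec-6-en-4-yl] O-phenyl carbonothioate | O=C1CC[C@H](OC(=S)Oc3ccccc3)[C@@]12C=C(C(C)C)CC[C@H]2C | intermediate
11 | (5R,10R)-10-methyl-7-(propan-2-yl)spiro[4.5]dec-6-en-1-one | O=C1CCC[C@@]12C=C(C(C)C)CC[C@H]2C | intermediate
12 | 2-hydroxy-4,6-dimethoxybenzaldehyde | COc1cc(O)c(C=O)c(OC)c1 | starting material
13 | 2,4-dimethoxy-6-(methoxymethoxy)benzaldehyde | COCOc1cc(OC)cc(OC)c1C=O | intermediate
14 | lithium (5R,10R)-10-methyl-7-(propan-2-yl)spiro[4.5]deca-1,6-dien-1-olate | [Li+].[O-]C1=CCC[C@@]12C=C(C(C)C)CC[C@H]2C | intermediate (not isolated)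
15 | (5R,10R)-2-{[2,4-dimethoxy-6-(methoxymethoxy)phenyl](hydroxy)methyl}-10-methyl-7-(propan-2-yl)spiro[4.5]dec-6-en-1-one (diastereomer mixture) | O=C1C(C(O)c3c(OC)cc(OC)cc3OCOC)CC[C@@]12C=C(C(C)C)CC[C@H]2C | intermediate
16 | (5R,10R)-2-[2,4-dimethoxy-6-(methoxymethoxy)benzoyl]-10-methyl-7-(propan-2-yl)spiro[4.5]dec-6-en-1-one | O=C1C(C(=O)c3c(OC)cc(OC)cc3OCOC)CC[C@@]12C=C(C(C)C)CC[C@H]2C | intermediate
17 | (2R,5R,10R)-2-[2,4-dimethoxy-6-(methoxymethoxy)benzoyl]-2,10-dimethyl-7-(propan-2-yl)spiro[4.5]dec-6-en-1-one | O=C1[C@](C)(C(=O)c3c(OC)cc(OC)cc3OCOC)CC[C@@]12C=C(C(C)C)CC[C@H]2C | intermediate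
18 | (2R,5R,10R)-2-(2-hydroxy-4,6-dimethoxybenzoyl)-2,10-dimethyl-7-(propan-2-yl)spiro[4.5]dec-6-en-1-one | O=C1[C@](C)(C(=O)c3c(OC)cc(OC)cc3O)CC[C@@]12C=C(C(C)C)CC[C@H]2C | intermediate (not isolated)
19 | (1R,3′aS,6R,9′aS)-3′a-hydroxy-6′,8′-dimethoxy-6,9′a-dimethyl-3-(propan-2-yl)-1′,2′,3′a,9′a-tetrahydro-9′H-spiro[cyclohex-2-ene-1,3′-cyclopenta[b]chromen]-9′-one | O=C1c2c(OC)cc(OC)cc2O[C@]2(O)[C@@]1(C)CC[C@@]21C=C(C(C)C)CC[C@H]1C | intermediate
20 | (1R,3′aS,6R,9′aR)-6′,8′-dimethoxy-6,9′a-dimethyl-3-(propan-2-yl)-1′,2′,3′a,9′a-tetrahydro-9′H-spiro[cyclohex-2-ene-1,3′-cyclopenta[b]chromen]-9′-one | O=C1c2c(OC)cc(OC)cc2O[C@@H]2[C@@]1(C)CC[C@@]21C=C(C(C)C)CC[C@H]1C | intermediate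
21 | 1-bromo-2-methylpropane | CC(C)CBr | starting material
22 | isobutylmagnesium bromide | CC(C)C[Mg]Br | intermediate (not isolated)
23 | isobutylcerium dichloride | CC(C)C[Ce](Cl)Cl | intermediate (not isolated)
24 | (1R,3′aS,6R,9′R,9′aR)-6′,8′-dimethoxy-6,9′a-dimethyl-9′-(2-methylpropyl)-3-(propan-2-yl)-1′,2′,9′,9′a-tetrahydro-3′aH-spiro[cyclohex-2-ene-1,3′-cyclopenta[b]chromen]-9′-ol | CC(C)C[C@]1(O)c2c(OC)cc(OC)cc2O[C@@H]2[C@@]1(C)CC[C@@]21C=C(C(C)C)CC[C@H]1C | intermediate
25 | (1R,3′aR,6R,9′R,9′aS)-6′,8′-dimethoxy-6,9′a-dimethyl-9′-(2-methylpropyl)-3-(propan-2-yl)-1′,2′,9′,9′a-tetrahydro-3′aH-spiro[cyclohex-2-ene-1,3′-cyclopenta[b]chromene] | CC(C)C[C@H]1c2c(OC)cc(OC)cc2O[C@@H]2[C@@]1(C)CC[C@@]21C=C(C(C)C)CC[C@H]1C | intermediate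
26 | 5′,7′-dibromo derivative of 25 | CC(C)C[C@H]1c2c(OC)c(Br)c(OC)c(Br)c2O[C@@H]2[C@@]1(C)CC[C@@]21C=C(C(C)C)CC[C@H]1C | intermediate
27 | 5′,7′-dilithio derivative of 25 | CC(C)C[C@H]1c2c(OC)c([Li])c(OC)c([Li])c2O[C@@H]2[C@@]1(C)CC[C@@]21C=C(C(C)C)CC[C@H]1C | intermediate (not isolated)
28 | (1R,3′aR,6R,9′R,9′aS)-6′,8′-dimethoxy-6,9′a-dimethyl-9′-(2-methylpropyl)-3-(propan-2-yl)-1′,2′,9′,9′a-tetrahydro-3′aH-spiro[cyclohex-2-ene-1,3′-cyclopenta[b]chromene]-5′,7′-dicarbaldehyde | CC(C)C[C@H]1c2c(OC)c(C=O)c(OC)c(C=O)c2O[C@@H]2[C@@]1(C)CC[C@@]21C=C(C(C)C)CC[C@H]1C | intermediate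
29 | (1R,3′aR,6R,9′R,9′aS)-6′,8′-dihydroxy-6,9′a-dimethyl-9′-(2-methylpropyl)-3-(propan-2-yl)-1′,2′,9′,9′a-tetrahydro-3′aH-spiro[cyclohex-2-ene-1,3′-cyclopenta[b]chromene]-5′,7′-dicarbaldehyde | CC(C)C[C@H]1c2c(O)c(C=O)c(O)c(C=O)c2O[C@@H]2[C@@]1(C)CC[C@@]21C=C(C(C)C)CC[C@H]1C | target

**Step count and risks**

Total step count: 18. Longest linear sequence: 17 steps (steps 1–7 and 9–18 from (R)-carvone); step 8 and the organometallic reagent of step 14 are side branches.

The three steps most likely to fail:

Step 4. The silyl enol ether may add in the conjugate sense, the allylic carbinol or its cation may lose a proton to give dienes before the acyl shift, and Lewis acid enolisation may erode the α′-methyl configuration before the aldol addition. The fallback sets out from 5. It is converted with 1,2-bis(trimethylsilyloxy)ethane and catalytic TMSOTf in CH2Cl2 at −78 °C into the ethylene ketal (10R)-10-methyl-7-(propan-2-yl)-1,4-dioxaspiro[4.5]dec-6-ene F1; these mild conditions should leave the alkene and the methyl centre in place. F1 is then treated with 6 and excess BF3·OEt2 in CH2Cl2 (−78 °C → rt). The ketal ionises to an alkoxyallyl cation that is attacked at the ketal carbon, and a second ionisation triggers the same acyl shift. Geminal acylation of ketals is the dependable form of this reaction, and the fallback comes back to the route at 8.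

Step 13. The carbonyl flanked by two quaternary carbons may resist hemiketal closure and ionisation, so that the silane reduces the aryl ketone or nothing reacts. The fallback sets out from 16 and also bypasses the face selectivity of step 11. Acid (TsOH, MeOH, 50 °C) removes the MOM group and cyclodehydrates the enolisable diketone to the chromone (1R,6R)-6′,8′-dimethoxy-6-methyl-3-(propan-2-yl)-1′,2′-dihydro-9′H-spiro[cyclohex-2-ene-1,3′-cyclopenta[b]chromen]-9′-one F2. L-Selectride (THF, −78 °C) should add hydride in the conjugate sense to C-3′a from the face of the alkene arm, giving the lithium enolate of 20, lithium 6′,8′-dimethoxy-6-methyl-3-(propan-2-yl)spiro[cyclohex-2-ene-1,3′-cyclopenta[b]chromen]-9′-olate F3. F3 is methylated in the same flask (MeI, HMPA, −78 → 0 °C) at C-9′a on the face of the new 3′a-H, the only face that leads to a cis-fused ring. The fallback comes back to the route at 20.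

Step 15. The silane may deliver hydride from the concave face and give the C-9′ epimer. The fallback sets out from 20 and reverses the order in which hydrogen and carbon are introduced. LiAlH4 (THF, 0 °C) reduces the ketone to the chromanol (1R,3′aS,6R,9′aS)-6′,8′-dimethoxy-6,9′a-dimethyl-3-(propan-2-yl)-1′,2′,9′,9′a-tetrahydro-3′aH-spiro[cyclohex-2-ene-1,3′-cyclopenta[b]chromen]-9′-ol F4. F4 is ionised with BF3·OEt2 in the presence of (2-methylallyl)trimethylsilane (CH2Cl2, −78 °C, Hosomi–Sakurai allylation), so that the carbon nucleophile takes the face that hydride preferred and gives the 9′-(2-methylprop-2-en-1-yl) analogue of 25 F5. The 1,1-disubstituted alkene of F5 is then hydrogenated selectively (H2, RhCl(PPh3)3, benzene, rt) in the presence of the trisubstituted ring alkene. The fallback comes back to the route at 25.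

Further compounds
F1 | step 4 | (10R)-10-methyl-7-(propan-2-yl)-1,4-dioxaspiro[4.5]dec-6-ene | CC(C)C1=CC2(OCCO2)[C@H](C)CC1
F2 | step 13 | (1R,6R)-6′,8′-dimethoxy-6-methyl-3-(propan-2-yl)-1′,2′-dihydro-9′H-spiro[cyclohex-2-ene-1,3′-cyclopenta[b]chromen]-9′-one | O=C1c2c(OC)cc(OC)cc2OC2=C1CC[C@@]21C=C(C(C)C)CC[C@H]1C
F3 | step 13 | lithium 6′,8′-dimethoxy-6-methyl-3-(propan-2-yl)spiro[cyclohex-2-ene-1,3′-cyclopenta[b]chromen]-9′-olate (enolate of 20, 3′a-H set) | [Li+].[O-]C1=C2CC[C@@]3(C=C(C(C)C)CC[C@H]3C)[C@@H]2Oc2cc(OC)cc(OC)c12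
F4 | step 15 | (1R,3′aS,6R,9′aS)-6′,8′-dimethoxy-6,9′a-dimethyl-3-(propan-2-yl)-1′,2′,9′,9′a-tetrahydro-3′aH-spiro[cyclohex-2-ene-1,3′-cyclopenta[b]chromen]-9′-ol (either C-9′ epimer) | OC1c2c(OC)cc(OC)cc2O[C@@H]2[C@@]1(C)CC[C@@]21C=C(C(C)C)CC[C@H]1C
F5 | step 15 | (1R,3′aR,6R,9′R,9′aS)-6′,8′-dimethoxy-6,9′a-dimethyl-9′-(2-methylprop-2-en-1-yl)-3-(propan-2-yl)-1′,2′,9′,9′a-tetrahydro-3′aH-spiro[cyclohex-2-ene-1,3′-cyclopenta[b]chromene] | CC(=C)C[C@H]1c2c(OC)cc(OC)cc2O[C@@H]2[C@@]1(C)CC[C@@]21C=C(C(C)C)CC[C@H]1C
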